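**Strategy.** Ring B (oxane O, C18–C22; target numbered C1 = CH2N to C30 = terminal CH3) is cut at C19–C20 and C21–C22, which makes C20–C21 a vinyl ether unit. In one flask, α-lithiated ethyl vinyl ether opens the C18/C19 epoxide 5 at C19, and the hydroxy enol ether so formed closes onto the oxocarbenium ion of the C22 aldehyde 8 to give the 2,6-cis oxan-4-one. The step exploits the all-equatorial C18/C20/C22 pattern of ring B: the purchased C18 centre fixes C22 in the chair closure and C20 in the next reduction. The furan on C17 then becomes ring A (Achmatowicz), and both polyene arms and the carbamate chain are attached late.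

Key step: step 4

Remark: ring A = oxane O/C12–C16, ring B = oxane O/C18–C22; "RB" = (2S,4S,6R)-6-[(2S)-1-(benzyloxy)propan-2-yl]-4-methoxyoxan-2-yl (C18–C24 part).
Remark: compounds 1, 2, 6, 9, 16, 27, 29, 34, 39, 48 and (+)-B-methoxydiisopinocampheylborane are taken as purchasable; step 4 is run in one flask without isolation.

Step 1
Reactants: 1 furan; 2 (R)-epichlorohydrin
Product: 5 (R)-2-(furan-2-ylmethyl)oxirane, via 2-furyllithium 3 (not isolated), via (R)-1-chloro-3-(furan-2-yl)propan-2-ol 4 (not isolated)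
Conditions: n-BuLi, THF, 0 °C; then 2, BF3·OEt2, −78 °C; then K2CO3, MeOH, rt
Reagents that add atoms: none
Why: α-lithiation of furan, BF3-assisted epoxide opening at the CH2 terminus and base closure of the chlorohydrin (Williamson) transpose the epoxide without touching the bought stereocentre, which becomes C18.

Step 2
Reactants: 6 methyl (S)-3-hydroxy-2-methylpropanoate
Product: 7 methyl (S)-3-(benzyloxy)-2-methylpropanoate
Conditions: BnOC(=NH)CCl3, TfOH (cat.), CH2Cl2/cyclohexane, rt
Reagents that add atoms: benzyl 2,2,2-trichloroacetimidate, ClC(Cl)(Cl)C(=N)OCc1ccccc1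
Why: acid-catalysed imidate benzylation avoids base, so the β-hydroxy ester neither epimerises nor eliminates.

Step 3
Reactants: 7 methyl (S)-3-(benzyloxy)-2-methylpropanoate
Product: 8 (S)-3-(benzyloxy)-2-methylpropanal
Conditions: DIBAL-H, CH2Cl2, −78 °C; Rochelle salt; used crude
Reagents that add atoms: none
Why: partial ester reduction through the tetrahedral aluminate that is stable at −78 °C gives the aldehyde, which is used at once to protect the α-centre (C23).

Step 4
Reactants: 5 (R)-2-(furan-2-ylmethyl)oxirane; 9 ethyl vinyl ether; 8 (S)-3-(benzyloxy)-2-methylpropanal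
Product: 13 (2R,6R)-2-[(2S)-1-(benzyloxy)propan-2-yl]-6-(furan-2-ylmethyl)oxan-4-one, via 1-ethoxyvinyllithium 10 (not isolated), via lithium (S)-4-ethoxy-1-(furan-2-yl)pent-4-en-2-olate 11 (not isolated), via O-ethyl oxocarbenium ion 12 (not isolated)
Conditions: 9, t-BuLi, THF, −78 → 0 °C; then 5, BF3·OEt2, −78 °C; then 8 (2 equiv), TMSOTf, CH2Cl2, −78 → −40 °C; 1 M HCl, THF, 0 °C
Reagents that add atoms: water, O
Why: Mechanism: 1-ethoxyvinyllithium 10 (an acyl-anion equivalent) opens the BF3-activated epoxide 5 by SN2 attack at the CH2 terminus C19 (C19–C20 formed, C18 untouched) to give alkoxide 11, which TMSOTf silylates and condenses with aldehyde 8 to an (E)-oxocarbenium ion that the tethered 2-ethoxyalkene attacks through its CH2 carbon C21 (C21–C22 formed) to give the O-ethyl oxocarbenium ion 12, hydrolysed to ketone 13 on acidic work-up. The closest known reaction types are the BF3-mediated opening of epoxides by organolithiums and the Prins-type (oxocarbenium–enol ether) cyclisation of hydroxy enol ethers to 2,6-cis-oxan-4-ones, here telescoped in one flask. Ring B closes in a 6-endo-trig mode with respect to the enol ether through a chair transition state. The new centre C22 is controlled by C18: the furfuryl group and the C22 substituent both sit equatorial on the chair, which gives the 2,6-cis ring, while C23 is carried in from 8. The step needs the intramolecular closure to outrun intermolecular aldol addition of the enol ether to 8 and Friedel–Crafts attack of the furan, and the much higher nucleophilicity of the 1,1-disubstituted enol ether in a six-membered chair closure at −78 °C should secure that; excess 10 is consumed by the surplus of 8.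

Step 5
Reactants: 13 (2R,6R)-2-[(2S)-1-(benzyloxy)propan-2-yl]-6-(furan-2-ylmethyl)oxan-4-one
Product: 14 (2R,4S,6S)-2-[(2S)-1-(benzyloxy)propan-2-yl]-6-(furan-2-ylmethyl)oxan-4-ol (all-cis)
Conditions: NaBH4, MeOH, −40 °C
Reagents that add atoms: none
Why: the small hydride adds axially to the chair oxan-4-one whose C18 and C22 groups are equatorial, so the C20 hydroxyl should come out equatorial and all-cis (substrate-controlled ketone reduction).

Step 6
Reactants: 14 all-cis oxan-4-ol
Product: 15 (2R,4S,6S)-2-[(2S)-1-(benzyloxy)propan-2-yl]-6-(furan-2-ylmethyl)-4-methoxyoxane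
Conditions: NaH, MeI, THF, 0 °C → rt
Reagents that add atoms: iodomethane, CI
Why: Williamson methylation of the only free hydroxyl installs the C20 methoxy group with retention.

Step 7
Reactants: 15 4-methoxyoxane with furfuryl group; 16 (R)-4-methyldihydrofuran-2(3H)-one
Product: 18 (3R)-4-hydroxy-3-methyl-1-[5-(RB-methyl)furan-2-yl]butan-1-one, via 5-lithiofuran 17 (not isolated)
Conditions: n-BuLi, THF, −78 → 0 °C; then 16, −78 °C; NH4Cl
Reagents that add atoms: none
Why: 2-alkylfurans lithiate at C5, and the lithiofuran should add once to the γ-lactone because the lactolate is stable at −78 °C, which delivers C9–C12 with the C10 centre of 16 untouched.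

Step 8
Reactants: 18 γ-hydroxy ketone
Product: 19 tert-butyldiphenylsilyl ether of 18
Conditions: TBDPSCl, imidazole, DMF, rt
Reagents that add atoms: tert-butyl(chloro)diphenylsilane, CC(C)(C)[Si](Cl)(c1ccccc1)c1ccccc1
Why: silylation of the primary alcohol gives an ether that should survive the acidic, organometallic and hydrogenolytic steps ahead.

Step 9
Reactants: 19 furyl ketone
Product: 20 (1S,3R)-4-[(tert-butyldiphenylsilyl)oxy]-3-methyl-1-[5-(RB-methyl)furan-2-yl]butan-1-ol
Conditions: RuCl(p-cymene)[(S,S)-TsDPEN] (1 mol%), HCO2H/Et3N (5:2), rt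
Reagents that add atoms: none
Why: Noyori asymmetric transfer hydrogenation of a 2-acylfuran, in which the (S,S)-ligand should set the C12 carbinol as S under catalyst control.

Step 10
Reactants: 20 (S)-furyl carbinol
Product: 21 6-hydroxy-2H-pyran-3(6H)-one carrying the C9–C11 chain at C12 and RB-CH2 at C16 (anomer mixture)
Conditions: NBS, NaHCO3, NaOAc, THF/H2O (4:1), 0 °C
Reagents that add atoms: water, O
Why: Achmatowicz rearrangement, in which the furan is oxidised to the ene-dione and the C12 hydroxyl closes onto the far carbonyl, so the carbinol oxygen becomes the ring A oxygen and C12 is retained.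

Step 11
Reactants: 21 pyranone hemiketal
Product: 22 2,6-cis-2H-pyran-3(6H)-one (C12 and C16 substituents cis)
Conditions: Et3SiH, TFA, CH2Cl2, −40 °C
Reagents that add atoms: none
Why: Kishi reduction, in which acid ionises the hemiketal to the cyclic oxocarbenium ion and the silane adds to C16 on the face opposite the C12 substituent, setting C16 cis to C12.

Step 12
Reactants: 22 2,6-cis enone
Product: 23 2,6-cis-5-methyloxan-3-one (C15 methyl trans to the C16 substituent)
Conditions: Me2CuLi (MeLi, CuI), Et2O, −78 °C; NH4Cl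
Reagents that add atoms: lithium dimethylcuprate, [Li+].C[Cu-]C
Why: Gilman 1,4-addition to the enone, with the methyl entering C15 anti to the neighbouring C16 substituent, while C12 (α to the ketone) stays in its thermodynamic equatorial position.

Step 13
Reactants: 23 oxan-3-one
Product: 24 tertiary alcohol with ring A complete (C13 methyl axial and cis to the C12 and C16 substituents, hydroxyl equatorial)
Conditions: MeMgBr, toluene, −78 °C; NH4Cl
Reagents that add atoms: methylmagnesium bromide, C[Mg]Br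
Why: Grignard 1,2-addition, in which the ring oxygen removes one 1,3-diaxial hydrogen from the chair oxan-3-one, so methyl should attack axially and leave the C13 hydroxyl equatorial, as in angular-methyl installations on polyether oxanones.

Step 14
Reactants: 24 benzyl ether
Product: 25 primary alcohol at C24
Conditions: H2 (1 atm), Pd/C, EtOAc, rt
Reagents that add atoms: none
Why: hydrogenolysis of the benzyl ether at a stage with no alkene present; the silyl ether, ethers and tertiary alcohol are inert.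

Step 15
Reactants: 25 primary alcohol
Product: 26 C24 aldehyde
Conditions: Dess–Martin periodinane, NaHCO3, CH2Cl2, 0 °C → rt
Reagents that add atoms: none
Why: buffered Dess–Martin oxidation gives the α-branched aldehyde without epimerising C23; the tertiary alcohol cannot be oxidised.

Step 16
Reactants: 26 aldehyde; 27 2-(triphenylphosphoranylidene)propanal
Product: 28 (24E)-enal (C24=C25, aldehyde at C26)
Conditions: toluene, 80 °C
Reagents that add atoms: none
Why: Wittig reaction of a stabilised ylide, which should give the E-trisubstituted enal under thermodynamic control of oxaphosphetane formation.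

Step 17
Reactants: 28 enal; 29 diethyl (E)-but-2-en-1-ylphosphonate
Product: 30 (24E,26E,28E)-triene, silyl ether at C9
Conditions: 29, LiHMDS (2.5 equiv), THF, −78 °C; then 28, −78 → 0 °C
Reagents that add atoms: none
Why: Horner–Wadsworth–Emmons olefination with an allylic phosphonate, whose lithium anion attacks through its α-carbon to give the new C26=C27 bond E, with the C28=C29 geometry carried in 29.

Step 18
Reactants: 30 silyl ether
Product: 31 C9 primary alcohol
Conditions: TBAF, AcOH, THF, rt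
Reagents that add atoms: none
Why: buffered fluoride cleaves the silyl ether without harming the triene.

Step 19
Reactants: 31 primary alcohol
Product: 32 C9 aldehyde
Conditions: Dess–Martin periodinane, NaHCO3, CH2Cl2, 0 °C
Reagents that add atoms: none
Why: buffered Dess–Martin oxidation tolerates the triene and the tertiary alcohol and keeps the C10 centre.

Step 20
Reactants: 32 aldehyde
Product: 33 (8E)-vinyl iodide (I–C8H=C9H–C10)
Conditions: CHI3, CrCl2, THF/1,4-dioxane, 0 °C → rt
Reagents that add atoms: iodoform, IC(I)I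
Why: Takai olefination with the gem-dichromium reagent is E-selective and non-basic, so C10 is not epimerised.

Step 21
Reactants: 34 ethyl (S)-4-chloro-3-hydroxybutanoate
Product: 35 ethyl (S)-3-[(tert-butyldimethylsilyl)oxy]-4-chlorobutanoate
Conditions: TBSCl, imidazole, DMF, rt
Reagents that add atoms: tert-butyl(chloro)dimethylsilane, CC(C)(C)[Si](C)(C)Cl
Why: silylation protects the bought C2 carbinol and blocks epoxide formation from the chlorohydrin.

Step 22
Reactants: 35 silyl ether ester
Product: 36 (S)-3-[(tert-butyldimethylsilyl)oxy]-4-chlorobutanal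
Conditions: DIBAL-H, CH2Cl2, −78 °C; Rochelle salt
Reagents that add atoms: none
Why: partial ester reduction at −78 °C gives the β-silyloxy aldehyde (C4).

Step 23
Reactants: 36 aldehyde
Product: 38 (4R,6S)-6-[(tert-butyldimethylsilyl)oxy]-7-chlorohept-1-en-4-ol, via diisopinocampheylborinate 37 (not isolated)
Conditions: (+)-Ipc2BOMe, allylMgBr, Et2O, −78 °C; then 36, −100 → −78 °C; NaOH, H2O2
Reagents that add atoms: allylmagnesium bromide, C=CC[Mg]Br
Why: Brown allylboration through a chair Zimmerman–Traxler transition state, in which the (+)-Ipc2B reagent should override the weak bias of the β-silyloxy group and set the C4 carbinol R (1,3-anti to C2).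

Step 24
Reactants: 38 homoallylic alcohol; 39 isopropenylboronic acid pinacol ester
Product: 40 (2Z,5R,7S)-7-[(tert-butyldimethylsilyl)oxy]-8-chloro-2-(4,4,5,5-tetramethyl-1,3,2-dioxaborolan-2-yl)oct-2-en-5-ol (boron trans to the chain)
Conditions: Hoveyda–Grubbs II (10 mol%), 39 (4 equiv), CH2Cl2, 40 °C
Reagents that add atoms: none
Why: olefin cross-metathesis of a terminal alkene with the 1,1-disubstituted vinyl boronate, in which the chain should end trans to the boryl group as it does with methacrylates, giving the C6=C7 geometry needed.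

Step 25
Reactants: 40 alkenyl boronate alcohol
Product: 42 C4 primary carbamate of 40, via N-trichloroacetyl carbamate 41 (not isolated)
Conditions: Cl3CC(O)NCO, CH2Cl2, 0 °C; then K2CO3, MeOH, 0 °C
Reagents that add atoms: trichloroacetyl isocyanate, O=C=NC(=O)C(Cl)(Cl)Cl
Why: the acyl isocyanate carbamoylates the secondary alcohol, and mild methanolysis removes the trichloroacetyl group to leave OC(O)NH2 with retention at C4.

Step 26
Reactants: 42 chloro carbamate
Product: 43 C1 azide (west fragment: azide, C2 silyl ether, C4 carbamate, C7 boronate)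
Conditions: NaN3, NaI (cat.), DMF, 80 °C
Reagents that add atoms: sodium azide, [Na+].[N-]=[N+]=[N-]
Why: SN2 displacement of the primary chloride introduces the nitrogen of C1; with the C4 oxygen capped no silyl migration is possible.

Step 27
Reactants: 33 vinyl iodide; 43 alkenyl boronate
Product: 44 coupled (6E,8E)-diene with complete carbon skeleton (C1 azide, C2 silyl ether)
Conditions: Pd(dppf)Cl2·CH2Cl2 (10 mol%), AsPh3, Cs2CO3, DMF/H2O, rt
Reagents that add atoms: none
Why: Suzuki–Miyaura coupling forms C7–C8 with retention of both alkene geometries; the phosphine-poor catalyst system should spare the azide.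

Step 28
Reactants: 44 silyl ether
Product: 45 C2 alcohol (azide retained)
Conditions: HF·pyridine, pyridine, THF, 0 °C → rt
Reagents that add atoms: none
Why: buffered HF removes the secondary silyl ether without carbamate migration or damage to the polyenes.

Step 29
Reactants: 45 azido alcohol
Product: 47 C1 primary amine, via iminophosphorane 46 (not isolated)
Conditions: PMe3, THF, rt; then H2O
Reagents that add atoms: none
Why: Staudinger reduction converts the azide into the amine chemoselectively in the presence of the alkenes and the carbamate.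

Step 30
Reactants: 48 methyl 2-methoxyacrylate
Product: 50 2-methoxyacrylic acid, via lithium 2-methoxyacrylate 49 (not isolated)
Conditions: LiOH, THF/H2O, 0 °C; then 1 M HCl to pH 3, 0 °C
Reagents that add atoms: lithium hydroxide, [Li+].[OH-]
Why: saponification followed by cold, brief acidification frees the acid before the enol ether can hydrolyse.

Step 31
Reactants: 47 amine; 50 2-methoxyacrylic acid
Product: 51 CNP0155183.1 (target)
Conditions: EDC·HCl, HOBt, i-Pr2NEt, CH2Cl2, 0 °C → rt
Reagents that add atoms: none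
Why: carbodiimide/HOBt amide coupling acylates the primary amine much faster than the secondary and tertiary alcohols, so no protecting group is needed in the last step.

**Compound list**

1 | furan | c1ccoc1 | starting material
2 | (R)-epichlorohydrin | ClC[C@H]1CO1 | starting material
3 | 2-furyllithium | [Li]c1ccco1 | intermediate
4 | (R)-1-chloro-3-(furan-2-yl)propan-2-ol | ClC[C@H](O)Cc1ccco1 | intermediate
5 | (R)-2-(furan-2-ylmethyl)oxirane | c1coc(C[C@@H]2CO2)c1 | intermediate
6 | methyl (S)-3-hydroxy-2-methylpropanoate | COC(=O)[C@@H](C)CO | starting material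
7 | methyl (S)-3-(benzyloxy)-2-methylpropanoate | COC(=O)[C@@H](C)COCc1ccccc1 | intermediate
8 | (S)-3-(benzyloxy)-2-methylpropanal | O=C[C@@H](C)COCc1ccccc1 | intermediate
9 | ethyl vinyl ether | C=COCC | starting material
10 | 1-ethoxyvinyllithium | [Li]C(=C)OCC | intermediate
11 | lithium (S)-4-ethoxy-1-(furan-2-yl)pent-4-en-2-olate | c1coc(C[C@@H]([O-])CC(=C)OCC)c1.[Li+] | intermediate
12 | O-ethyl oxocarbenium ion of 13 (4-ethoxyoxan-4-ylium) | c1coc(C[C@@H]2CC(=[O+]CC)C[C@H]([C@@H](C)COCc3ccccc3)O2)c1 | intermediate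
13 | (2R,6R)-2-[(2S)-1-(benzyloxy)propan-2-yl]-6-(furan-2-ylmethyl)oxan-4-one | c1coc(C[C@@H]2CC(=O)C[C@H]([C@@H](C)COCc3ccccc3)O2)c1 | intermediate
14 | (2R,4S,6S)-2-[(2S)-1-(benzyloxy)propan-2-yl]-6-(furan-2-ylmethyl)oxan-4-ol | c1coc(C[C@@H]2C[C@H](O)C[C@H]([C@@H](C)COCc3ccccc3)O2)c1 | intermediate
15 | (2R,4S,6S)-2-[(2S)-1-(benzyloxy)propan-2-yl]-6-(furan-2-ylmethyl)-4-methoxyoxane | c1coc(C[C@@H]2C[C@H](OC)C[C@H]([C@@H](C)COCc3ccccc3)O2)c1 | intermediate
16 | (R)-4-methyldihydrofuran-2(3H)-one | C[C@H]1COC(=O)C1 | starting material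
17 | 5-lithio derivative of 15 | [Li]c1ccc(C[C@@H]2C[C@H](OC)C[C@H]([C@@H](C)COCc3ccccc3)O2)o1 | intermediate
18 | (3R)-4-hydroxy-3-methyl-1-[5-(RB-methyl)furan-2-yl]butan-1-one | OC[C@H](C)CC(=O)c1ccc(C[C@@H]2C[C@H](OC)C[C@H]([C@@H](C)COCc3ccccc3)O2)o1 | intermediate
19 | tert-butyldiphenylsilyl ether of 18 | CC(C)(C)[Si](c4ccccc4)(c5ccccc5)OC[C@H](C)CC(=O)c1ccc(C[C@@H]2C[C@H](OC)C[C@H]([C@@H](C)COCc3ccccc3)O2)o1 | intermediate
20 | (1S,3R)-4-[(tert-butyldiphenylsilyl)oxy]-3-methyl-1-[5-(RB-methyl)furan-2-yl]butan-1-ol | CC(C)(C)[Si](c4ccccc4)(c5ccccc5)OC[C@H](C)C[C@@H](c1ccc(C[C@@H]2C[C@H](OC)C[C@H]([C@@H](C)COCc3ccccc3)O2)o1)O | intermediate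
21 | Achmatowicz product: 6-hydroxy-2H-pyran-3(6H)-one with the C9–C11 chain on C12 and RB-CH2 on C16, anomer mixture | CC(C)(C)[Si](c4ccccc4)(c5ccccc5)OC[C@H](C)C[C@@H]1OC(O)(C[C@@H]2C[C@H](OC)C[C@H]([C@@H](C)COCc3ccccc3)O2)C=CC1=O | intermediate
22 | 2,6-cis-2H-pyran-3(6H)-one (C12/C16 cis) | CC(C)(C)[Si](c4ccccc4)(c5ccccc5)OC[C@H](C)C[C@@H]1O[C@H](C[C@@H]2C[C@H](OC)C[C@H]([C@@H](C)COCc3ccccc3)O2)C=CC1=O | intermediate
23 | 2,6-cis-5-methyloxan-3-one (C15 methyl trans to C16 substituent) | CC(C)(C)[Si](c4ccccc4)(c5ccccc5)OC[C@H](C)C[C@@H]1O[C@H](C[C@@H]2C[C@H](OC)C[C@H]([C@@H](C)COCc3ccccc3)O2)[C@@H](C)CC1=O | intermediate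
24 | tertiary alcohol, ring A complete (C13 axial methyl, equatorial OH); C9 OTBDPS, C24 OBn | CC(C)(C)[Si](c4ccccc4)(c5ccccc5)OC[C@H](C)C[C@@H]1O[C@H](C[C@@H]2C[C@H](OC)C[C@H]([C@@H](C)COCc3ccccc3)O2)[C@@H](C)C[C@@]1(C)O | intermediate
25 | C24 primary alcohol (debenzylated 24) | CC(C)(C)[Si](c4ccccc4)(c5ccccc5)OC[C@H](C)C[C@@H]1O[C@H](C[C@@H]2C[C@H](OC)C[C@H]([C@@H](C)CO)O2)[C@@H](C)C[C@@]1(C)O | intermediate
26 | C24 aldehyde | CC(C)(C)[Si](c4ccccc4)(c5ccccc5)OC[C@H](C)C[C@@H]1O[C@H](C[C@@H]2C[C@H](OC)C[C@H]([C@@H](C)C=O)O2)[C@@H](C)C[C@@]1(C)O | intermediate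
27 | 2-(triphenylphosphoranylidene)propanal | CC(C=O)=P(c1ccccc1)(c1ccccc1)c1ccccc1 | starting material
28 | (24E)-2-methyl enal (aldehyde C26) | CC(C)(C)[Si](c4ccccc4)(c5ccccc5)OC[C@H](C)C[C@@H]1O[C@H](C[C@@H]2C[C@H](OC)C[C@H]([C@@H](C)/C=C(C)/C=O)O2)[C@@H](C)C[C@@]1(C)O | intermediate
29 | diethyl (E)-but-2-en-1-ylphosphonate | C/C=C/CP(=O)(OCC)OCC | starting material
30 | (24E,26E,28E)-triene, C9 OTBDPS | CC(C)(C)[Si](c4ccccc4)(c5ccccc5)OC[C@H](C)C[C@@H]1O[C@H](C[C@@H]2C[C@H](OC)C[C@H]([C@@H](C)/C=C(C)/C=C/C=C/C)O2)[C@@H](C)C[C@@]1(C)O | intermediate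
31 | triene C9 primary alcohol | OC[C@H](C)C[C@@H]1O[C@H](C[C@@H]2C[C@H](OC)C[C@H]([C@@H](C)/C=C(C)/C=C/C=C/C)O2)[C@@H](C)C[C@@]1(C)O | intermediate
32 | triene C9 aldehyde | O=C[C@H](C)C[C@@H]1O[C@H](C[C@@H]2C[C@H](OC)C[C@H]([C@@H](C)/C=C(C)/C=C/C=C/C)O2)[C@@H](C)C[C@@]1(C)O | intermediate
33 | (8E)-vinyl iodide (east–centre fragment C8–C30) | I/C=C/[C@H](C)C[C@@H]1O[C@H](C[C@@H]2C[C@H](OC)C[C@H]([C@@H](C)/C=C(C)/C=C/C=C/C)O2)[C@@H](C)C[C@@]1(C)O | intermediate
34 | ethyl (S)-4-chloro-3-hydroxybutanoate | ClC[C@@H](O)CC(=O)OCC | starting material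
35 | ethyl (S)-3-[(tert-butyldimethylsilyl)oxy]-4-chlorobutanoate | ClC[C@@H](O[Si](C)(C)C(C)(C)C)CC(=O)OCC | intermediate
36 | (S)-3-[(tert-butyldimethylsilyl)oxy]-4-chlorobutanal | ClC[C@@H](O[Si](C)(C)C(C)(C)C)CC=O | intermediate
37 | diisopinocampheylborinate of 38 | ClC[C@@H](O[Si](C)(C)C(C)(C)C)C[C@@H](CC=C)OB([C@H]1C[C@H]2C[C@@H]([C@@H]1C)C2(C)C)[C@H]1C[C@H]2C[C@@H]([C@@H]1C)C2(C)C | intermediate
38 | (4R,6S)-6-[(tert-butyldimethylsilyl)oxy]-7-chlorohept-1-en-4-ol | ClC[C@@H](O[Si](C)(C)C(C)(C)C)C[C@@H](CC=C)O | intermediate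
39 | isopropenylboronic acid pinacol ester | CC(=C)B1OC(C)(C)C(C)(C)O1 | starting material
40 | (2Z,5R,7S)-7-[(tert-butyldimethylsilyl)oxy]-8-chloro-2-(pinacolboryl)oct-2-en-5-ol | ClC[C@@H](O[Si](C)(C)C(C)(C)C)C[C@@H](C/C=C(C)/B1OC(C)(C)C(C)(C)O1)O | intermediate
41 | N-trichloroacetyl carbamate of 40 | ClC[C@@H](O[Si](C)(C)C(C)(C)C)C[C@@H](C/C=C(C)/B1OC(C)(C)C(C)(C)O1)OC(=O)NC(=O)C(Cl)(Cl)Cl | intermediate
42 | primary carbamate of 40 | ClC[C@@H](O[Si](C)(C)C(C)(C)C)C[C@@H](C/C=C(C)/B1OC(C)(C)C(C)(C)O1)OC(N)=O | intermediate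
43 | azide of 42 (west fragment C1–C7) | [N-]=[N+]=NC[C@@H](O[Si](C)(C)C(C)(C)C)C[C@@H](C/C=C(C)/B1OC(C)(C)C(C)(C)O1)OC(N)=O | intermediate
44 | coupled azide, C2 OTBS | [N-]=[N+]=NC[C@@H](O[Si](C)(C)C(C)(C)C)C[C@@H](C/C=C(C)/C=C/[C@H](C)C[C@@H]1O[C@H](C[C@@H]2C[C@H](OC)C[C@H]([C@@H](C)/C=C(C)/C=C/C=C/C)O2)[C@@H](C)C[C@@]1(C)O)OC(N)=O | intermediate
45 | azido alcohol (C2 OH) | [N-]=[N+]=NC[C@@H](O)C[C@@H](C/C=C(C)/C=C/[C@H](C)C[C@@H]1O[C@H](C[C@@H]2C[C@H](OC)C[C@H]([C@@H](C)/C=C(C)/C=C/C=C/C)O2)[C@@H](C)C[C@@]1(C)O)OC(N)=O | intermediate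
46 | trimethyliminophosphorane of 45 | CP(C)(C)=NC[C@@H](O)C[C@@H](C/C=C(C)/C=C/[C@H](C)C[C@@H]1O[C@H](C[C@@H]2C[C@H](OC)C[C@H]([C@@H](C)/C=C(C)/C=C/C=C/C)O2)[C@@H](C)C[C@@]1(C)O)OC(N)=O | intermediate
47 | C1 amine | NC[C@@H](O)C[C@@H](C/C=C(C)/C=C/[C@H](C)C[C@@H]1O[C@H](C[C@@H]2C[C@H](OC)C[C@H]([C@@H](C)/C=C(C)/C=C/C=C/C)O2)[C@@H](C)C[C@@]1(C)O)OC(N)=O | intermediate
48 | methyl 2-methoxyacrylate | C=C(OC)C(=O)OC | starting material
49 | lithium 2-methoxyacrylate | C=C(OC)C(=O)[O-].[Li+] | intermediate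
50 | 2-methoxyacrylic acid | C=C(OC)C(=O)O | intermediate
51 | CNP0155183.1 (2S,4R,6E,8E,10R,12S,13R,15S,16R,18S,20S,22R,23S,24E,26E,28E) | C=C(OC)C(=O)NC[C@@H](O)C[C@@H](C/C=C(C)/C=C/[C@H](C)C[C@@H]1O[C@H](C[C@@H]2C[C@H](OC)C[C@H]([C@@H](C)/C=C(C)/C=C/C=C/C)O2)[C@@H](C)C[C@@]1(C)O)OC(N)=O | target

**Totals.** 31 steps in all; longest linear sequence 23 steps (steps 2–20, 27–29 and 31, from the hydroxy ester 6 to the target; step 1, steps 21–26 and step 30 feed in as branches).

**Steps most likely to fail**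

1. Step 4. The telescoped sequence may divert through incomplete epoxide opening, hydrolysis of the enol ether before cyclisation, intermolecular aldol addition or oligomerisation, or enolisation of 8 with erosion at C23. Fallback: from 5, lithium acetylide–ethylenediamine in DMSO opens the epoxide to (S)-1-(furan-2-yl)pent-4-yn-2-ol F1. Its dianion (n-BuLi, 2 equiv) adds to 8 to give the ynediol F2 as a mixture at the propargylic carbinol, which the next step erases. A gold(I)-catalysed Meyer–Schuster rearrangement (Ph3PAuNTf2, MeOH, toluene) moves that oxygen to C20 and gives the (E)-β′-hydroxy enone F3. Amberlyst-15 in CH2Cl2 then closes ring B by reversible 6-endo oxa-Michael addition and should settle on the thermodynamic 2,6-cis ketone 13.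

2. Step 24. Cross-metathesis with the hindered 1,1-disubstituted boronate may stop at low conversion, favour homodimerisation of 38, or give a poor geometric ratio. Fallback: from 36, allenylboronic acid pinacol ester with (R)-TRIP phosphoric acid gives the homopropargylic alcohol (4R,6S)-6-[(tert-butyldimethylsilyl)oxy]-7-chlorohept-1-yn-4-ol F4. Dianion C-methylation (n-BuLi, 2.1 equiv; MeI) gives the 2-alkyne F5. Hydrozirconation with excess Cp2Zr(H)Cl, which places zirconium on the methyl-bearing carbon, followed by iodine gives the (E)-2-iodoalkene F6. Miyaura borylation (B2pin2, PdCl2(PPh3)2, KOPh, toluene, 50 °C) with retention returns to 40.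

3. Step 17. The delocalised phosphonate anion may give E/Z mixtures at C26=C27 or scramble the C28=C29 geometry. Fallback: from 28, Takai olefination (CHI3, CrCl2, THF/dioxane) gives the (24E,26E)-dienyl iodide F7, and Suzuki coupling with (E)-prop-1-enylboronic acid (Pd(PPh3)4, TlOEt, THF/H2O) gives 30 with each double bond set by a stereospecific step.

**Further compounds**

F1 | step 4 | (S)-1-(furan-2-yl)pent-4-yn-2-ol | c1coc(C[C@@H](O)CC#C)c1
F2 | step 4 | ynediol: 1-(benzyloxy)-8-(furan-2-yl)-2-methyloct-4-yne-3,7-diol, (2S,7S), mixture at C3 | c1coc(C[C@@H](O)CC#CC(O)[C@@H](C)COCc2ccccc2)c1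
F3 | step 4 | (E)-β′-hydroxy enone: 8-(benzyloxy)-1-(furan-2-yl)-2-hydroxy-7-methyloct-5-en-4-one, furfuryl carbinol S, methyl centre as in 8 | c1coc(C[C@@H](O)CC(=O)/C=C/[C@@H](C)COCc2ccccc2)c1
F4 | step 24 | (4R,6S)-6-[(tert-butyldimethylsilyl)oxy]-7-chlorohept-1-yn-4-ol | ClC[C@@H](O[Si](C)(C)C(C)(C)C)C[C@@H](CC#C)O
F5 | step 24 | (5R,7S)-7-[(tert-butyldimethylsilyl)oxy]-8-chlorooct-2-yn-5-ol | ClC[C@@H](O[Si](C)(C)C(C)(C)C)C[C@@H](CC#CC)O
F6 | step 24 | (2E,5R,7S)-7-[(tert-butyldimethylsilyl)oxy]-8-chloro-2-iodooct-2-en-5-ol | ClC[C@@H](O[Si](C)(C)C(C)(C)C)C[C@@H](C/C=C(C)/I)O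
F7 | step 17 | (24E,26E)-dienyl iodide (iodine on C27), otherwise as 28 | CC(C)(C)[Si](c4ccccc4)(c5ccccc5)OC[C@H](C)C[C@@H]1O[C@H](C[C@@H]2C[C@H](OC)C[C@H]([C@@H](C)/C=C(C)/C=C/I)O2)[C@@H](C)C[C@@]1(C)O
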